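The route hinges on disconnecting the C2'–C3' bond of the cis pyranone ring (ring C' of the primed flavanone unit). The key step exploits the fact that C2' is a CH flanked by O1' and the anisyl ring B', that is, the benzylic methylene of a 4-methoxybenzyl aryl ether, which a rhodium carbene at C3' can reach through a six-membered transition state. In one operation the C–H insertion closes ring C', forms C2'–C3' and sets both cis stereocentres. The precursor is the preformed trans-(2S,3R)-flavanone carrying at C3 a diazoketone whose aryl ring (ring A') bears the ortho 4-methoxybenzyl ether and two silyl ethers.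

Key step: step 7

Numbering: unprimed atoms and rings A, B, C belong to the trans unit, primed atoms and rings A', B', C' to the cis unit; the target is (2S,3R,2'S,3'S). TBS = tert-butyldimethylsilyl, PMB = 4-methoxybenzyl.
Assumption 1: natural (2S)-isosakuranetin is bought as the single enantiomer and supplies C2; its enantiomeric purity would be verified by chiral HPLC before use.
Assumption 2: one enantiomer of the catalyst is taken as the matched partner of the (2S,3R) substrate for the (2'S,3'S) outcome; which one is not asserted.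

Step 1
Reactants: 1 2',4',6'-trihydroxyacetophenone; 2 tert-butyldimethylsilyl chloride
Product: 3 1-[2-hydroxy-4,6-bis(tert-butyldimethylsilyloxy)phenyl]ethan-1-one
Conditions: TBSCl (2.1 equiv), imidazole, DMF/CH2Cl2, 0 °C to rt
Reagents that add atoms: 2 tert-butyldimethylsilyl chloride, CC(C)(C)[Si](C)(C)Cl
Why: Imidazole-promoted phenol silylation takes the unchelated 4'-OH and one of the two equivalent ortho OH groups, while the last OH is deactivated by its hydrogen bond to the acetyl carbonyl, so two equivalents of silyl chloride should stop at the bis-silyl ether.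

Step 2
Reactants: 3 1-[2-hydroxy-4,6-bis(tert-butyldimethylsilyloxy)phenyl]ethan-1-one; 4 4-methoxybenzyl alcohol
Product: 5 1-[2-(4-methoxybenzyloxy)-4,6-bis(tert-butyldimethylsilyloxy)phenyl]ethan-1-one
Conditions: PMBOH (1.3 equiv), PPh3, DIAD, THF, 0 °C to rt
Reagents that add atoms: 4 4-methoxybenzyl alcohol, COc1ccc(CO)cc1
Why: The Mitsunobu etherification alkylates the acidic chelated phenol under neutral conditions, so the base-labile aryl silyl ethers never meet carbonate or a free phenoxide at elevated temperature.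

Step 3
Reactants: 5 1-[2-(4-methoxybenzyloxy)-4,6-bis(tert-butyldimethylsilyloxy)phenyl]ethan-1-one
Product: 7 2-bromo-1-[2-(4-methoxybenzyloxy)-4,6-bis(tert-butyldimethylsilyloxy)phenyl]ethan-1-one, via trimethylsilyl enol ether 6 (not isolated)
Conditions: TMSOTf, Et3N, CH2Cl2, 0 °C; NaHCO3 wash; crude 6, NBS, THF, −78 °C
Reagents that add atoms: N-bromosuccinimide, O=C1CCC(=O)N1Br; trimethylsilyl triflate, C[Si](C)(C)OS(=O)(=O)C(F)(F)F (its silyl group stays in 6 only)
Why: Soft enolisation gives the silyl enol ether of the methyl ketone, and its electrophilic α-bromination with NBS at low temperature should be much faster than bromination of the electron-rich but silyl-shielded arene and releases no HBr that could cleave the PMB or silyl ethers.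

Step 4
Reactants: 8 (2S)-isosakuranetin, (2S)-5,7-dihydroxy-2-(4-methoxyphenyl)chroman-4-one; 2 tert-butyldimethylsilyl chloride
Product: 9 (2S)-5,7-bis(tert-butyldimethylsilyloxy)-2-(4-methoxyphenyl)chroman-4-one
Conditions: TBSCl (3 equiv), imidazole, DMF, rt to 40 °C
Reagents that add atoms: 2 tert-butyldimethylsilyl chloride, CC(C)(C)[Si](C)(C)Cl
Why: Phenol silylation under imidazole catalysis, driven with excess reagent to cover the chelated 5-OH, uses a base far too weak to enolise C3, so the (2S) centre from the chiral pool is not exposed to ring opening and reclosure.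

Step 5
Reactants: 9 (2S)-5,7-bis(tert-butyldimethylsilyloxy)-2-(4-methoxyphenyl)chroman-4-one; 7 2-bromo-1-[2-(4-methoxybenzyloxy)-4,6-bis(tert-butyldimethylsilyloxy)phenyl]ethan-1-one
Product: 11 (2S,3R)-5,7-bis(tert-butyldimethylsilyloxy)-2-(4-methoxyphenyl)-3-{2-[2-(4-methoxybenzyloxy)-4,6-bis(tert-butyldimethylsilyloxy)phenyl]-2-oxoethyl}chroman-4-one, via lithium enolate 10 (not isolated)
Conditions: LiN(SiMe3)2 (1.05 equiv), THF, −78 °C; 7 (1.2 equiv), −78 to −50 °C; AcOH, −78 °C
Reagents that add atoms: none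
Why: Kinetic lithium enolate C-alkylation (SN2) with a phenacyl-type bromide, among the fastest SN2 electrophiles, should consume the enolate at −78 °C before E1cB opening of the pyranone can start; the bromide is approached anti to the C2 anisyl group, which sets C3 as (R), trans to C2, the arrangement that is also thermodynamically preferred should any epimerisation occur.

Step 6
Reactants: 11 (2S,3R)-5,7-bis(tert-butyldimethylsilyloxy)-2-(4-methoxyphenyl)-3-{2-[2-(4-methoxybenzyloxy)-4,6-bis(tert-butyldimethylsilyloxy)phenyl]-2-oxoethyl}chroman-4-one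
Product: 14 (2S,3R)-3-{1-diazo-2-[2-(4-methoxybenzyloxy)-4,6-bis(tert-butyldimethylsilyloxy)phenyl]-2-oxoethyl}-5,7-bis(tert-butyldimethylsilyloxy)-2-(4-methoxyphenyl)chroman-4-one, via lithium enolate 12 (not isolated), via trifluoroacetyl diketone 13 (not isolated)
Conditions: LiN(SiMe3)2 (1.1 equiv), THF, −78 °C; CF3CO2CH2CF3, −78 °C; aq NH4Cl; crude 13, MsN3, Et3N, H2O (1 equiv), MeCN, rt
Reagents that add atoms: methanesulfonyl azide, CS(=O)(=O)N=[N+]=[N-]; 2,2,2-trifluoroethyl trifluoroacetate, O=C(OCC(F)(F)F)C(F)(F)F (its acyl group stays in 13 only)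
Why: Regitz diazo transfer in its detrifluoroacetylative variant: LiN(SiMe3)2 should remove a hydrogen from the less hindered secondary C3' position in preference to the tertiary C3–H, Claisen-type trifluoroacetylation activates that carbon, and the sulfonyl azide then delivers N2 with loss of the trifluoroacetyl group as the N-acylsulfonamide; no new stereocentre is formed and C3 rests in its trans (R) configuration.

Step 7
Reactants: 14 (2S,3R)-3-{1-diazo-2-[2-(4-methoxybenzyloxy)-4,6-bis(tert-butyldimethylsilyloxy)phenyl]-2-oxoethyl}-5,7-bis(tert-butyldimethylsilyloxy)-2-(4-methoxyphenyl)chroman-4-one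
Product: 15 (2S,3R,2'S,3'S)-5,5',7,7'-tetrakis(tert-butyldimethylsilyloxy)-2,2'-bis(4-methoxyphenyl)-[3,3'-bichromane]-4,4'-dione
Conditions: Rh2(PTTL)4, dirhodium tetrakis[N-phthaloyl-tert-leucinate] (2 mol %, its enantiomer chosen for 2'S,3'S), toluene, −78 °C to 0 °C; neutral work-up
Reagents that add atoms: none
Why: Rh2(PTTL)4 takes N2 from 14 to give an electrophilic rhodium carbene at C3', which inserts into one C–H bond of the O1'–CH2–anisyl group through a concerted, asynchronous three-centre transition state with hydride-like transfer to C3' and retention at C2'. The closest known reaction type is the intramolecular carbene C–H insertion of ortho-alkoxyaryl diazoketones next to the ether oxygen, which gives cis-2,3-disubstituted chroman-4-ones. Ring C' is closed as a six-membered ring by 1,6-C–H insertion (carbene carbon C3' as atom 1, C2' as atom 6), the usual 1,5-position being the oxygen O1' itself. C2' is set by which of the two diastereotopic benzylic hydrogens is replaced and C3' by the carbene face that bonds, both read by the chiral phthalimido-carboxylate pocket with a bias from the neighbouring C3 centre, and the compact cyclic transition state should place the B' anisyl group and the C3 substituent cis, the kinetic arrangement. The step needs insertion to win over the 1,2-hydride shift from C3 and over oxonium ylide formation at O1' with subsequent benzyl shift: the C3–H is alpha to the C4 carbonyl and so a poor hydride donor, the C2'–H bonds are activated by O1' and the 4-methoxyphenyl ring, the aryl ether and silyl ether oxygens are weak and shielded Lewis bases, the bulky tert-leucinate ligands and the low temperature disfavour the shift and ylide paths, and the silyl groups offer no activated C–H bond.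

Step 8
Reactants: 15 (2S,3R,2'S,3'S)-5,5',7,7'-tetrakis(tert-butyldimethylsilyloxy)-2,2'-bis(4-methoxyphenyl)-[3,3'-bichromane]-4,4'-dione
Product: 16 (2S,3R,2'S,3'S)-5,5',7,7'-tetrahydroxy-2,2'-bis(4-methoxyphenyl)-[3,3'-bichromane]-4,4'-dione (CNP0260837.2)
Conditions: HF·pyridine, pyridine, THF, 0 °C to rt
Reagents that add atoms: none
Why: Fluoride-mediated cleavage of aryl silyl ethers under pyridine-buffered, non-basic conditions should free the four phenols without enolising C3', so the kinetically formed 2',3'-cis ring is carried into the target unchanged.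

Compound list
1 | 2',4',6'-trihydroxyacetophenone | CC(=O)c1c(O)cc(O)cc1O | starting material
2 | tert-butyldimethylsilyl chloride | CC(C)(C)[Si](C)(C)Cl | starting material
3 | 1-[2-hydroxy-4,6-bis(TBSO)phenyl]ethan-1-one | CC(=O)c1c(O)cc(O[Si](C)(C)C(C)(C)C)cc1O[Si](C)(C)C(C)(C)C | intermediate
4 | 4-methoxybenzyl alcohol | COc1ccc(CO)cc1 | starting material
5 | 1-[2-(4-methoxybenzyloxy)-4,6-bis(TBSO)phenyl]ethan-1-one | CC(=O)c1c(OCc2ccc(OC)cc2)cc(O[Si](C)(C)C(C)(C)C)cc1O[Si](C)(C)C(C)(C)C | intermediate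
6 | trimethylsilyl enol ether of 5, {1-[2-(4-methoxybenzyloxy)-4,6-bis(TBSO)phenyl]ethenyloxy}trimethylsilane (not isolated) | C=C(O[Si](C)(C)C)c1c(OCc2ccc(OC)cc2)cc(O[Si](C)(C)C(C)(C)C)cc1O[Si](C)(C)C(C)(C)C | intermediate
7 | 2-bromo-1-[2-(4-methoxybenzyloxy)-4,6-bis(TBSO)phenyl]ethan-1-one | BrCC(=O)c1c(OCc2ccc(OC)cc2)cc(O[Si](C)(C)C(C)(C)C)cc1O[Si](C)(C)C(C)(C)C | intermediate
8 | (2S)-isosakuranetin, (2S)-5,7-dihydroxy-2-(4-methoxyphenyl)chroman-4-one | COc1ccc([C@H]2Oc3cc(O)cc(O)c3C(=O)C2)cc1 | starting material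
9 | (2S)-5,7-bis(TBSO)-2-(4-methoxyphenyl)chroman-4-one | COc1ccc([C@H]2Oc3cc(O[Si](C)(C)C(C)(C)C)cc(O[Si](C)(C)C(C)(C)C)c3C(=O)C2)cc1 | intermediate
10 | lithium (2S)-5,7-bis(TBSO)-2-(4-methoxyphenyl)-2H-chromen-4-olate (not isolated) | COc1ccc([C@H]2Oc3cc(O[Si](C)(C)C(C)(C)C)cc(O[Si](C)(C)C(C)(C)C)c3C(O[Li])=C2)cc1 | intermediate
11 | (2S,3R)-5,7-bis(TBSO)-2-(4-methoxyphenyl)-3-{2-[2-(4-methoxybenzyloxy)-4,6-bis(TBSO)phenyl]-2-oxoethyl}chroman-4-one | COc1ccc([C@H]2Oc3cc(O[Si](C)(C)C(C)(C)C)cc(O[Si](C)(C)C(C)(C)C)c3C(=O)[C@@H]2CC(=O)c2c(O[Si](C)(C)C(C)(C)C)cc(O[Si](C)(C)C(C)(C)C)cc2OCc2ccc(OC)cc2)cc1 | intermediate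
12 | lithium (Z)-2-[(2S,3R)-5,7-bis(TBSO)-2-(4-methoxyphenyl)-4-oxochroman-3-yl]-1-[2-(4-methoxybenzyloxy)-4,6-bis(TBSO)phenyl]ethen-1-olate (not isolated) | COc1ccc([C@H]2Oc3cc(O[Si](C)(C)C(C)(C)C)cc(O[Si](C)(C)C(C)(C)C)c3C(=O)[C@@H]2/C=C(\O[Li])c2c(O[Si](C)(C)C(C)(C)C)cc(O[Si](C)(C)C(C)(C)C)cc2OCc2ccc(OC)cc2)cc1 | intermediate
13 | (2S,3R)-5,7-bis(TBSO)-2-(4-methoxyphenyl)-3-{4,4,4-trifluoro-1-[2-(4-methoxybenzyloxy)-4,6-bis(TBSO)phenyl]-1,3-dioxobutan-2-yl}chroman-4-one, C3' epimers and enol forms (not isolated) | COc1ccc([C@H]2Oc3cc(O[Si](C)(C)C(C)(C)C)cc(O[Si](C)(C)C(C)(C)C)c3C(=O)[C@@H]2C(C(=O)C(F)(F)F)C(=O)c2c(O[Si](C)(C)C(C)(C)C)cc(O[Si](C)(C)C(C)(C)C)cc2OCc2ccc(OC)cc2)cc1 | intermediate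
14 | (2S,3R)-3-{1-diazo-2-[2-(4-methoxybenzyloxy)-4,6-bis(TBSO)phenyl]-2-oxoethyl}-5,7-bis(TBSO)-2-(4-methoxyphenyl)chroman-4-one | COc1ccc([C@H]2Oc3cc(O[Si](C)(C)C(C)(C)C)cc(O[Si](C)(C)C(C)(C)C)c3C(=O)[C@@H]2C(=[N+]=[N-])C(=O)c3c(O[Si](C)(C)C(C)(C)C)cc(O[Si](C)(C)C(C)(C)C)cc3OCc2ccc(OC)cc2)cc1 | intermediate
15 | (2S,3R,2'S,3'S)-5,5',7,7'-tetrakis(TBSO)-2,2'-bis(4-methoxyphenyl)-[3,3'-bichromane]-4,4'-dione | COc1ccc([C@H]2Oc3cc(O[Si](C)(C)C(C)(C)C)cc(O[Si](C)(C)C(C)(C)C)c3C(=O)[C@@H]2[C@@H]2C(=O)c3c(O[Si](C)(C)C(C)(C)C)cc(O[Si](C)(C)C(C)(C)C)cc3O[C@@H]2c2ccc(OC)cc2)cc1 | intermediate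
16 | (2S,3R,2'S,3'S)-5,5',7,7'-tetrahydroxy-2,2'-bis(4-methoxyphenyl)-[3,3'-bichromane]-4,4'-dione | COc1ccc([C@H]2Oc3cc(O)cc(O)c3C(=O)[C@@H]2[C@@H]2C(=O)c3c(O)cc(O)cc3O[C@@H]2c2ccc(OC)cc2)cc1 | target

Total step count: 8. Longest linear sequence: 7 steps (steps 1, 2, 3, 5, 6, 7, 8, from 2',4',6'-trihydroxyacetophenone).

Steps most likely to fail

1. Step 7. The carbene may suffer 1,2-hydride migration from C3 to give an enedione. It may be trapped by O1' as an oxonium ylide that then shifts the benzyl group. A mismatched catalyst–substrate pairing would erode facial selectivity. The cis ring may also epimerise to trans on work-up. The fallback leaves carbene chemistry and sets out from 9. Its lithium enolate 10 (LiN(SiMe3)2, THF, −78 °C) would be coupled oxidatively with CuCl2 (known oxidative enolate homocoupling), each C3 bonding anti to its anisyl group. This should give the C2-symmetric all-trans (2S,3R,2'S,3'R)-5,5',7,7'-tetrakis(TBSO)-2,2'-bis(4-methoxyphenyl)-[3,3'-bichromane]-4,4'-dione F1. One equivalent of LiN(SiMe3)2 at −78 °C would then give the all-trans dimer mono-lithium C3'-enolate F2; either half gives the same species. Kinetic protonation at −78 °C with a bulky phenol, from the face opposite the pseudoaxial B' anisyl group, should place the C3 substituent cis to that ring and so return to the route at 15. Unchanged F1 would be recycled.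

2. Step 5. The enolate may open by E1cB to the chalcone phenoxide, which would lose the C2 centre. Proton exchange with the bromoketone and silyl transfer from O5 to the enolate oxygen are further drains. The fallback sets out from 9. Soft enolisation (TMSOTf, Et3N, CH2Cl2, 0 °C), which never forms a free enolate, would give (2S)-5,7-bis(TBSO)-2-(4-methoxyphenyl)-4-(trimethylsilyloxy)-2H-chromene F3. Visible-light photoredox coupling of F3 with bromoketone 7 (Ir(ppy)3, tris(2-phenylpyridinato)iridium, blue LEDs, K2HPO4, MeCN, rt) is the known radical alkylation of silyl enol ethers by α-bromoketones to 1,4-diketones. It would add the phenacyl radical to C3 anti to the anisyl group and return to the route at 11.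

3. Step 6. Deprotonation may occur at C3 instead of C3', leading to acylation at the wrong carbon or ring opening. Silyl transfer to the enolate oxygen and hydrolysis of the ortho silyl ethers in the aqueous amine are further risks. The fallback sets out from 11. Condensation with tert-butoxybis(dimethylamino)methane (toluene, 60 °C) can only give an enaminone at the C3' methylene, namely (2S,3R)-3-{(E)-1-(dimethylamino)-3-[2-(4-methoxybenzyloxy)-4,6-bis(TBSO)phenyl]-3-oxoprop-1-en-2-yl}-5,7-bis(TBSO)-2-(4-methoxyphenyl)chroman-4-one F4. Diazo transfer to this enaminone with MsN3 (MeCN, rt) is a known cycloaddition–fragmentation that expels an N-sulfonylformamidine. It would return to the route at 14 without any strong-base enolisation.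

Further compounds
F1 | step 7 | (2S,3R,2'S,3'R)-5,5',7,7'-tetrakis(TBSO)-2,2'-bis(4-methoxyphenyl)-[3,3'-bichromane]-4,4'-dione | COc1ccc([C@H]2Oc3cc(O[Si](C)(C)C(C)(C)C)cc(O[Si](C)(C)C(C)(C)C)c3C(=O)[C@@H]2[C@H]2C(=O)c3c(O[Si](C)(C)C(C)(C)C)cc(O[Si](C)(C)C(C)(C)C)cc3O[C@@H]2c2ccc(OC)cc2)cc1
F2 | step 7 | all-trans dimer mono-lithium C3'-enolate | COc1ccc([C@H]2Oc3cc(O[Si](C)(C)C(C)(C)C)cc(O[Si](C)(C)C(C)(C)C)c3C(=O)[C@@H]2C2=C(O[Li])c3c(O[Si](C)(C)C(C)(C)C)cc(O[Si](C)(C)C(C)(C)C)cc3O[C@@H]2c2ccc(OC)cc2)cc1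
F3 | step 5 | (2S)-5,7-bis(TBSO)-2-(4-methoxyphenyl)-4-(trimethylsilyloxy)-2H-chromene | COc1ccc([C@H]2Oc3cc(O[Si](C)(C)C(C)(C)C)cc(O[Si](C)(C)C(C)(C)C)c3C(O[Si](C)(C)C)=C2)cc1
F4 | step 6 | (2S,3R)-3-{(E)-1-(dimethylamino)-3-[2-(4-methoxybenzyloxy)-4,6-bis(TBSO)phenyl]-3-oxoprop-1-en-2-yl}-5,7-bis(TBSO)-2-(4-methoxyphenyl)chroman-4-one | COc1ccc([C@H]2Oc3cc(O[Si](C)(C)C(C)(C)C)cc(O[Si](C)(C)C(C)(C)C)c3C(=O)[C@@H]2/C(=C\N(C)C)C(=O)c2c(O[Si](C)(C)C(C)(C)C)cc(O[Si](C)(C)C(C)(C)C)cc2OCc2ccc(OC)cc2)cc1
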